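Cuts: once the three O-substituents are adjusted (phenol O–Si, C2 O–acetyl and O–isopropyl), the quinone ring is cut at C1–C6, between the carbonyl carbon next to the oxygenated C2 and the aryl-bearing C6. This contracts it to a 4-styrylcyclobutenone, whose C3–aryl bond and C4–C5 (ring–vinyl) bond are then cut back to diisopropyl squarate.
Enabling feature: quinone atoms C1(=O)–C2(O)–C3(aryl)–C4(=O) are four contiguous ring carbons at the oxidation level of a squaric ester, and the remaining edge C5(H)=C6(aryl) is exactly the two alkene carbons of an (E)-beta-styryl group.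
Forward order: both benzene rings are bought. The styryl unit and then the aryl unit are attached to the four-membered ring, the second with a 1,3-carbonyl shift that places it beside the carbinol carbon. Heat expands the four-membered ring by the two styryl carbons to the six-membered hydroquinone, and oxidation gives the quinone.
End game: isopropyl to hydrogen to acetyl at the C2 oxygen while both phenols stay silylated, then acidic fluoride.
Stereochemistry: the target has no stereocentre. The cyclobutenone carbinol centres are racemic and vanish on aromatisation, and the only stereo-element, the E alkene from the Takai olefination, is consumed in the ring closure.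

Key step: step 6

Assumption: the new carbonyl oxygen formed in step 5 is taken to come from the water of the quench, the isopropoxy group leaving as propan-2-ol.

Step 1
Reactants: 1 4-hydroxybenzaldehyde
Product: 2 4-(triisopropylsilyloxy)benzaldehyde
Conditions: TIPSCl, imidazole, DMF, rt
Reagents that add atoms: chlorotriisopropylsilane CC(C)[Si](Cl)(C(C)C)C(C)C
Why: Imidazole-promoted silylation of a phenol is routine, and the bulky aryl silyl ether removes the acidic proton and should tolerate the organolithium, oxidant and Lewis acid used later.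

Step 2
Reactants: 2 4-(triisopropylsilyloxy)benzaldehyde
Product: 3 (E)-1-(2-iodoethenyl)-4-(triisopropylsilyloxy)benzene
Conditions: CHI3, CrCl2, THF, 0 °C to rt
Reagents that add atoms: iodoform IC(I)I
Why: In the Takai iodo-olefination the geminal dichromium reagent made from CHI3 and CrCl2 adds to the aldehyde and eliminates to the vinyl iodide, aromatic aldehydes favouring the E isomer, under conditions that leave the silyl ether alone.

Step 3
Reactants: 3 (E)-1-(2-iodoethenyl)-4-(triisopropylsilyloxy)benzene; 4 diisopropyl squarate (3,4-diisopropoxycyclobut-3-ene-1,2-dione)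
Product: 7 racemic 2,3-diisopropoxy-4-[(E)-2-(4-triisopropylsilyloxyphenyl)ethenyl]-4-(trimethylsilyloxy)cyclobut-2-en-1-one, via vinyllithium 5 (not isolated), via lithium alkoxide 6 (not isolated)
Conditions: t-BuLi (2 equiv), Et2O, −78 °C; cannulate into 4, THF, −78 °C; TMSCl, −78 to 0 °C
Reagents that add atoms: chlorotrimethylsilane C[Si](C)(C)Cl
Why: Iodine–lithium exchange of an alkenyl iodide keeps the E geometry, the vinyllithium adds 1,2 to one of the two equivalent squarate carbonyls (the standard first squarate addition, new carbinol centre racemic), and silylating the alkoxide in the same flask blocks this oxygen so that only the later carbinol can ionise.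

Step 4
Reactants: 8 4-bromophenol
Product: 9 (4-bromophenoxy)triisopropylsilane
Conditions: TIPSCl, imidazole, DMF, rt
Reagents that add atoms: chlorotriisopropylsilane CC(C)[Si](Cl)(C(C)C)C(C)C
Why: This is the same routine phenol silylation as in step 1, giving a bromide fit for halogen–lithium exchange.

Step 5
Reactants: 9 (4-bromophenoxy)triisopropylsilane; 7 racemic 2,3-diisopropoxy-4-[(E)-2-(4-triisopropylsilyloxyphenyl)ethenyl]-4-(trimethylsilyloxy)cyclobut-2-en-1-one
Product: 13 racemic 2-isopropoxy-3-[4-(triisopropylsilyloxy)phenyl]-4-[(E)-2-(4-triisopropylsilyloxyphenyl)ethenyl]-4-(trimethylsilyloxy)cyclobut-2-en-1-one, via aryllithium 10 (not isolated), via lithium carbinolate 11 (not isolated), via tertiary trifluoroacetate 12 (not isolated)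
Conditions: n-BuLi, THF, −78 °C; 7, THF, −78 °C; (CF3CO)2O, −78 °C; then cold aqueous pH 7 buffer, to rt
Reagents that add atoms: water O
Why: Bromine–lithium exchange, 1,2-addition to the remaining vinylogous-ester carbonyl and trifluoroacetylation of the only free alkoxide let that carbinol ionise to an aryl- and alkoxy-stabilised cyclobutenyl cation whose distal isopropoxy terminus is hydrolysed in the quench, which is the well-known 1,3-carbonyl transposition of squarate adducts and sets the aryl group beside the silyloxy carbon; a competing conjugate addition–elimination at the beta-isopropoxy carbon would give the same 13.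

Step 6
Reactants: 13 racemic 2-isopropoxy-3-[4-(triisopropylsilyloxy)phenyl]-4-[(E)-2-(4-triisopropylsilyloxyphenyl)ethenyl]-4-(trimethylsilyloxy)cyclobut-2-en-1-one
Product: 16 2-isopropoxy-3,6-bis[4-(triisopropylsilyloxy)phenyl]-4-(trimethylsilyloxy)phenol, via dienylketene 14 (not isolated), via cyclohexadienone 15 (not isolated)
Conditions: toluene (degassed, dilute), 110 °C
Reagents that add atoms: none
Why: Heat opens the strained, donor-substituted cyclobutenone by conrotatory 4π electrocyclic cleavage of the C1–C4 bond to dienylketene 14. The ketene carbon (old C1) then bonds to the aryl-bearing terminal styryl carbon in a 6π electrocyclisation across the ketene C=C, the C3=C4 and the styryl C=C units, closing the one new ring, the six-membered carbocycle, as cyclohexadienone 15. Tautomerisation of 15 moves the hydrogen of its only stereocentre (C6, formed racemic) to the carbonyl oxygen, so no stereocentre remains and aromatisation makes the sequence irreversible. The closest known reaction type is the Moore ring expansion of 4-alkenyl-4-hydroxy- or 4-silyloxycyclobutenones to hydroquinones. The selectivity needed is torquoselectivity in the ring opening, which the C4 silyloxy donor secures by rotating outward so that the styryl group turns inward, cis to the ketene, while any ketene with the styryl group outward can only revert to 13. The substitution pattern (aryl groups para, isopropoxy para to hydrogen) is not at stake here because the order C1(=O)–C2(OiPr)–C3(aryl)–C4(O)(styryl) in 13 fixes it, and the E alkene holds its aryl group away from the closing termini.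

Step 7
Reactants: 16 2-isopropoxy-3,6-bis[4-(triisopropylsilyloxy)phenyl]-4-(trimethylsilyloxy)phenol
Product: 17 2-isopropoxy-3,6-bis[4-(triisopropylsilyloxy)phenyl]cyclohexa-2,5-diene-1,4-dione
Conditions: (NH4)2Ce(NO3)6 (2 equiv), MeCN–H2O, 0 °C
Reagents that add atoms: none
Why: Two-electron oxidation of a hydroquinone monosilyl ether, whose labile aryl trimethylsilyl ether hydrolyses in the acidic aqueous medium, is fast and stops at the quinone, while the hindered aryl silyl ethers and the isopropyl vinylogous ester should be inert over the short contact time.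

Step 8
Reactants: 17 2-isopropoxy-3,6-bis[4-(triisopropylsilyloxy)phenyl]cyclohexa-2,5-diene-1,4-dione
Product: 19 2-hydroxy-3,6-bis[4-(triisopropylsilyloxy)phenyl]cyclohexa-2,5-diene-1,4-dione, via dichloroboryl ether 18 (not isolated)
Conditions: BCl3, CH2Cl2, −78 to −20 °C; then H2O
Reagents that add atoms: none
Why: In this Lewis-acid dealkylation BCl3 binds between the C1 carbonyl oxygen and the neighbouring ether oxygen and chloride removes the secondary alkyl group, the known selective cleavage of isopropyl ethers next to a carbonyl, under non-basic conditions that the aryl silyl ethers should withstand.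

Step 9
Reactants: 19 2-hydroxy-3,6-bis[4-(triisopropylsilyloxy)phenyl]cyclohexa-2,5-diene-1,4-dione
Product: 20 2-acetoxy-3,6-bis[4-(triisopropylsilyloxy)phenyl]cyclohexa-2,5-diene-1,4-dione
Conditions: Ac2O, pyridine, CH2Cl2, 0 °C
Reagents that add atoms: acetic anhydride CC(=O)OC(C)=O
Why: O-Acetylation of the acidic quinone hydroxyl, the only free OH in 19, is routine for hydroxyquinones, and low temperature with short contact limits nucleophilic attack at the free C5 position.

Step 10
Reactants: 20 2-acetoxy-3,6-bis[4-(triisopropylsilyloxy)phenyl]cyclohexa-2,5-diene-1,4-dione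
Product: 21 neonambiquinone A (2-acetoxy-3,6-bis(4-hydroxyphenyl)cyclohexa-2,5-diene-1,4-dione)
Conditions: HF·pyridine, THF, 0 °C to rt (polyethylene vessel); weakly acidic buffer work-up
Reagents that add atoms: none
Why: Fluoride-driven Si–O cleavage in an acidic, weakly nucleophilic medium should remove both aryl silyl ethers while sparing the acetoxyquinone, a vinylogous mixed anhydride that basic fluoride or alkoxide would cleave.

Compound list
1 | 4-hydroxybenzaldehyde | O=Cc1ccc(O)cc1 | starting material
2 | 4-(triisopropylsilyloxy)benzaldehyde | O=Cc1ccc(O[Si](C(C)C)(C(C)C)C(C)C)cc1 | intermediate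
3 | (E)-1-(2-iodoethenyl)-4-(triisopropylsilyloxy)benzene | I/C=C/c1ccc(O[Si](C(C)C)(C(C)C)C(C)C)cc1 | intermediate
4 | diisopropyl squarate (3,4-diisopropoxycyclobut-3-ene-1,2-dione) | CC(C)OC1=C(OC(C)C)C(=O)C1=O | starting material
5 | (E)-2-[4-(triisopropylsilyloxy)phenyl]ethenyllithium | [Li]/C=C/c1ccc(O[Si](C(C)C)(C(C)C)C(C)C)cc1 | intermediate
6 | lithium alkoxide of racemic 4-hydroxy-2,3-diisopropoxy-4-[(E)-2-(4-triisopropylsilyloxyphenyl)ethenyl]cyclobut-2-en-1-one | CC(C)OC1=C(OC(C)C)C([O-])(/C=C/c2ccc(O[Si](C(C)C)(C(C)C)C(C)C)cc2)C1=O.[Li+] | intermediate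
7 | racemic 2,3-diisopropoxy-4-[(E)-2-(4-triisopropylsilyloxyphenyl)ethenyl]-4-(trimethylsilyloxy)cyclobut-2-en-1-one | CC(C)OC1=C(OC(C)C)C(O[Si](C)(C)C)(/C=C/c2ccc(O[Si](C(C)C)(C(C)C)C(C)C)cc2)C1=O | intermediate
8 | 4-bromophenol | Oc1ccc(Br)cc1 | starting material
9 | (4-bromophenoxy)triisopropylsilane | CC(C)[Si](Oc1ccc(Br)cc1)(C(C)C)C(C)C | intermediate
10 | 4-(triisopropylsilyloxy)phenyllithium | [Li]c1ccc(O[Si](C(C)C)(C(C)C)C(C)C)cc1 | intermediate
11 | lithium carbinolate from 1,2-addition of 10 to 7 (racemic, mixture of diastereomers) | CC(C)OC1=C(OC(C)C)C(O[Si](C)(C)C)(/C=C/c2ccc(O[Si](C(C)C)(C(C)C)C(C)C)cc2)C1([O-])c3ccc(O[Si](C(C)C)(C(C)C)C(C)C)cc3.[Li+] | intermediate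
12 | trifluoroacetate of the carbinol in 11 (racemic, mixture of diastereomers) | CC(C)OC1=C(OC(C)C)C(O[Si](C)(C)C)(/C=C/c2ccc(O[Si](C(C)C)(C(C)C)C(C)C)cc2)C1(OC(=O)C(F)(F)F)c3ccc(O[Si](C(C)C)(C(C)C)C(C)C)cc3 | intermediate
13 | racemic 2-isopropoxy-3-[4-(triisopropylsilyloxy)phenyl]-4-[(E)-2-(4-triisopropylsilyloxyphenyl)ethenyl]-4-(trimethylsilyloxy)cyclobut-2-en-1-one | CC(C)OC1=C(c2ccc(O[Si](C(C)C)(C(C)C)C(C)C)cc2)C(O[Si](C)(C)C)(/C=C/c2ccc(O[Si](C(C)C)(C(C)C)C(C)C)cc2)C1=O | intermediate
14 | (3E,5E)-2-isopropoxy-3,6-bis[4-(triisopropylsilyloxy)phenyl]-4-(trimethylsilyloxy)hexa-1,3,5-trien-1-one (dienylketene, styryl cis to the ketene-bearing carbon) | O=C=C(OC(C)C)/C(c1ccc(O[Si](C(C)C)(C(C)C)C(C)C)cc1)=C(\C=C\c1ccc(O[Si](C(C)C)(C(C)C)C(C)C)cc1)O[Si](C)(C)C | intermediate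
15 | racemic 2-isopropoxy-3,6-bis[4-(triisopropylsilyloxy)phenyl]-4-(trimethylsilyloxy)cyclohexa-2,4-dien-1-one | CC(C)OC1=C(c2ccc(O[Si](C(C)C)(C(C)C)C(C)C)cc2)C(O[Si](C)(C)C)=CC(c2ccc(O[Si](C(C)C)(C(C)C)C(C)C)cc2)C1=O | intermediate
16 | 2-isopropoxy-3,6-bis[4-(triisopropylsilyloxy)phenyl]-4-(trimethylsilyloxy)phenol | CC(C)Oc1c(-c2ccc(O[Si](C(C)C)(C(C)C)C(C)C)cc2)c(O[Si](C)(C)C)cc(-c2ccc(O[Si](C(C)C)(C(C)C)C(C)C)cc2)c1O | intermediate
17 | 2-isopropoxy-3,6-bis[4-(triisopropylsilyloxy)phenyl]cyclohexa-2,5-diene-1,4-dione | CC(C)OC1=C(c2ccc(O[Si](C(C)C)(C(C)C)C(C)C)cc2)C(=O)C=C(c2ccc(O[Si](C(C)C)(C(C)C)C(C)C)cc2)C1=O | intermediate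
18 | 2-(dichloroboryloxy)-3,6-bis[4-(triisopropylsilyloxy)phenyl]cyclohexa-2,5-diene-1,4-dione | ClB(Cl)OC1=C(c2ccc(O[Si](C(C)C)(C(C)C)C(C)C)cc2)C(=O)C=C(c2ccc(O[Si](C(C)C)(C(C)C)C(C)C)cc2)C1=O | intermediate
19 | 2-hydroxy-3,6-bis[4-(triisopropylsilyloxy)phenyl]cyclohexa-2,5-diene-1,4-dione | OC1=C(c2ccc(O[Si](C(C)C)(C(C)C)C(C)C)cc2)C(=O)C=C(c2ccc(O[Si](C(C)C)(C(C)C)C(C)C)cc2)C1=O | intermediate
20 | 2-acetoxy-3,6-bis[4-(triisopropylsilyloxy)phenyl]cyclohexa-2,5-diene-1,4-dione | CC(=O)OC1=C(c2ccc(O[Si](C(C)C)(C(C)C)C(C)C)cc2)C(=O)C=C(c2ccc(O[Si](C(C)C)(C(C)C)C(C)C)cc2)C1=O | intermediate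
21 | neonambiquinone A (2-acetoxy-3,6-bis(4-hydroxyphenyl)cyclohexa-2,5-diene-1,4-dione) | CC(=O)OC1=C(c2ccc(O)cc2)C(=O)C=C(c2ccc(O)cc2)C1=O | target

Total step count: 10. Longest linear sequence: 9 steps (1 to 2 to 3 to 7 to 13 to 16 to 17 to 19 to 20 to 21).

Steps most likely to fail

**Step 5.** The process to fear is loss of regiochemical control in the anhydride quench. The trimethylsilyl ether may be cleaved, or the silyloxy-bearing carbon may ionise in competition with the new carbinol, and addition to the hindered vinylogous-ester carbonyl may be sluggish. The fallback gives up the transposition. It relies on the innate carbonyl selectivity of an aryl alkoxy cyclobutenedione, paired with an alpha-styryl instead of a beta-styryl nucleophile, which maps onto the same quinone.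
- It sets out from 9 and 4. Aryllithium 10 is added to 4 to give racemic 4-hydroxy-2,3-diisopropoxy-4-[4-(triisopropylsilyloxy)phenyl]cyclobut-2-en-1-one F1. A trace of HCl in CH2Cl2 converts this into 3-isopropoxy-4-[4-(triisopropylsilyloxy)phenyl]cyclobut-3-ene-1,2-dione F2.
- A second portion of 10 is acylated with N-methoxy-N-methylacetamide to 1-[4-(triisopropylsilyloxy)phenyl]ethanone F3. Condensation with 2,4,6-triisopropylbenzenesulfonohydrazide gives the (E)-sulfonylhydrazone F4. A Shapiro reaction (n-BuLi, 2 equiv, THF, −78 to 0 °C) then gives 1-[4-(triisopropylsilyloxy)phenyl]ethenyllithium F5.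
- F5 should add to the carbonyl of F2 next to the isopropoxy-bearing carbon, the other being deactivated as a vinylogous ester. This gives racemic 4-hydroxy-3-isopropoxy-2-[4-(triisopropylsilyloxy)phenyl]-4-{1-[4-(triisopropylsilyloxy)phenyl]ethenyl}cyclobut-2-en-1-one F6.
- Heating F6 in toluene triggers the same type of ring expansion, now closing onto the CH2 terminus, to 2-isopropoxy-3,6-bis[4-(triisopropylsilyloxy)phenyl]benzene-1,4-diol F7. Ag2O oxidises F7 to 17, where the route is rejoined.

**Step 8.** The processes to fear are conjugate addition of chloride or HCl to the unsubstituted C5 position of the quinone, erosion of the aryl silyl ethers, and incomplete dealkylation. The fallback moves the dealkylation to the arene oxidation level, where no conjugate acceptor exists. It sets out from 16. With BCl3 in CH2Cl2 the C1 phenol binds boron and delivers it to the neighbouring aryl isopropyl ether, and the trimethylsilyl group falls off in the work-up. This should give 3,6-bis[4-(triisopropylsilyloxy)phenyl]benzene-1,2,4-triol F8. Oxidation of F8 with Ag2O leads directly to 19, so step 7 is bypassed as well.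

**Step 10.** The process to fear is loss or intermolecular transfer of the acetyl group from the activated enol acetate during or after desilylation. The fallback reverses the order of the last two operations and uses acidity instead of protection for chemoselectivity. It sets out from 19, which carries nothing labile and is desilylated with HF·pyridine to 2-hydroxy-3,6-bis(4-hydroxyphenyl)cyclohexa-2,5-diene-1,4-dione F9. The quinone hydroxyl of F9 is a vinylogous carboxylic acid, several pK units more acidic than the phenols. One equivalent of 2,6-lutidine should therefore ionise it alone. One equivalent of Ac2O in THF at low temperature should then acetylate that oxyanion to give 21.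

Further compounds
F1 | step 5 | racemic 4-hydroxy-2,3-diisopropoxy-4-[4-(triisopropylsilyloxy)phenyl]cyclobut-2-en-1-one | CC(C)OC1=C(OC(C)C)C(O)(c2ccc(O[Si](C(C)C)(C(C)C)C(C)C)cc2)C1=O
F2 | step 5 | 3-isopropoxy-4-[4-(triisopropylsilyloxy)phenyl]cyclobut-3-ene-1,2-dione | CC(C)OC1=C(c2ccc(O[Si](C(C)C)(C(C)C)C(C)C)cc2)C(=O)C1=O
F3 | step 5 | 1-[4-(triisopropylsilyloxy)phenyl]ethanone | CC(=O)c1ccc(O[Si](C(C)C)(C(C)C)C(C)C)cc1
F4 | step 5 | (E)-2,4,6-triisopropylbenzenesulfonylhydrazone of F3 | C/C(c1ccc(O[Si](C(C)C)(C(C)C)C(C)C)cc1)=N\NS(=O)(=O)c1c(C(C)C)cc(C(C)C)cc1C(C)C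
F5 | step 5 | 1-[4-(triisopropylsilyloxy)phenyl]ethenyllithium | [Li]C(=C)c1ccc(O[Si](C(C)C)(C(C)C)C(C)C)cc1
F6 | step 5 | racemic 4-hydroxy-3-isopropoxy-2-[4-(triisopropylsilyloxy)phenyl]-4-{1-[4-(triisopropylsilyloxy)phenyl]ethenyl}cyclobut-2-en-1-one | CC(C)OC1=C(c2ccc(O[Si](C(C)C)(C(C)C)C(C)C)cc2)C(=O)C1(O)C(=C)c3ccc(O[Si](C(C)C)(C(C)C)C(C)C)cc3
F7 | step 5 | 2-isopropoxy-3,6-bis[4-(triisopropylsilyloxy)phenyl]benzene-1,4-diol | CC(C)Oc1c(-c2ccc(O[Si](C(C)C)(C(C)C)C(C)C)cc2)c(O)cc(-c2ccc(O[Si](C(C)C)(C(C)C)C(C)C)cc2)c1O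
F8 | step 8 | 3,6-bis[4-(triisopropylsilyloxy)phenyl]benzene-1,2,4-triol | Oc1c(-c2ccc(O[Si](C(C)C)(C(C)C)C(C)C)cc2)c(O)cc(-c2ccc(O[Si](C(C)C)(C(C)C)C(C)C)cc2)c1O
F9 | step 10 | 2-hydroxy-3,6-bis(4-hydroxyphenyl)cyclohexa-2,5-diene-1,4-dione | OC1=C(c2ccc(O)cc2)C(=O)C=C(c2ccc(O)cc2)C1=O
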